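**Plan**

1. Retrosynthesis: cut the C9–O anisoate, return the C8–OH/C9–O pair to a C8=C9 alkene through its β-epoxide, cut C8–CH3 (to a C8 enol triflate) and one methyl of the isopropyl group (to a C4 acetyl), then cut C4–C5.
2. Enabling feature: in the five-membered ring C1–C2–C3–C4–C5 the ring-fusion carbinol C5 sits next to C4, whose side chain can be an acetyl group, so C4–C5 is an aldol bond. C1 is quaternary and carries both C5 and C10, which can both be carbonyls, so the bicycle unravels to an achiral 2,2-disubstituted cycloheptane-1,3-dione.
3. Forward: the seven-membered ring is bought as cycloheptane-1,3-dione; methylation, palladium allylation, cross-metathesis with methyl vinyl ketone and hydrogenation join the 4-oxopentyl chain at C1; the amine-catalysed aldol then closes the five-membered ring.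
4. After that: acetyl to isopropyl; the C10 carbonyl is relayed to C8 (enol triflate, alkene, allylic oxidation); reductive triflation and methyl coupling give the C8-methyl C8=C9 alkene; epoxidation, hydrolysis and anisoylation finish.
5. Stereochemistry: C1, C5 and C4 come from the chiral amine in the aldol (cis fusion enforced by the tether); C8 and C9 come from delivery of the epoxide oxygen by the C5 hydroxyl, followed by opening at C8 with inversion.

Key step: step 5

Remark on numbering: C1 = ring-fusion C–CH3, C2/C3 = CH2 pair of the five-membered ring, C4 = CH–isopropyl, C5 = ring-fusion C–OH, C6/C7 = CH2 pair, C8 = C(CH3)OH, C9 = CH–O-anisoyl, C10 = CH2 between C9 and C1. β is the face that carries the C1 methyl group (wedged when C1 is drawn above C5 with the five-membered ring on the left); absolute configurations are those of the SMILES strings.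

Assumption: the cinchona-derived primary amine is taken to be the pseudo-enantiomer that selects the ring carbonyl leading to the (1S,4S,5S) ketol; the first run shows which one this is, and nothing else changes with the choice.

**Route**

Step 1
Reactants: 1 cycloheptane-1,3-dione; 2 iodomethane
Product: 3 2-methylcycloheptane-1,3-dione
Conditions: MeI (1.05 equiv), K2CO3 (1.1 equiv), acetone, reflux
Reagents that add atoms: iodomethane (2), CI
Why: The C2–H between the two carbonyls is by far the most acidic position, so carbonate forms the soft β-diketone enolate that is C-methylated by iodomethane (enolate C-alkylation), one equivalent of electrophile keeping dimethylation low.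

Step 2
Reactants: 3 2-methylcycloheptane-1,3-dione; 4 allyl acetate
Product: 5 2-allyl-2-methylcycloheptane-1,3-dione
Conditions: allyl acetate (1.3 equiv), Pd(PPh3)4 (2 mol%), DBU (1.2 equiv), toluene, 60 °C
Reagents that add atoms: allyl acetate (4), C=CCOC(C)=O
Why: In this Tsuji–Trost allylation the stabilised enolate of the 2-alkyl-1,3-dione attacks the π-allylpalladium complex at carbon, which avoids the O-alkylation seen with ordinary alkyl halides and creates the quaternary, still non-stereogenic C1.

Step 3
Reactants: 5 2-allyl-2-methylcycloheptane-1,3-dione; 6 methyl vinyl ketone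
Product: 7 (E)-2-methyl-2-(4-oxopent-2-en-1-yl)cycloheptane-1,3-dione
Conditions: methyl vinyl ketone (3 equiv), second-generation Grubbs catalyst RuCl2(=CHPh)(PCy3)(H2IMes) (3 mol%), CH2Cl2, 40 °C
Reagents that add atoms: methyl vinyl ketone (6), CC(=O)C=C
Why: Olefin cross-metathesis between a terminal alkene that homodimerises readily and an electron-poor enone that does not should give the E-enone selectively, the ketone carbonyls being inert to the ruthenium carbene.

Step 4
Reactants: 7 (E)-2-methyl-2-(4-oxopent-2-en-1-yl)cycloheptane-1,3-dione
Product: 8 2-methyl-2-(4-oxopentyl)cycloheptane-1,3-dione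
Conditions: H2 (1 atm), 10% Pd/C, EtOAc, rt
Reagents that add atoms: none
Why: Heterogeneous catalytic hydrogenation saturates the conjugated C=C much faster than any ketone carbonyl and forms no stereocentre.

Step 5
Reactants: 8 2-methyl-2-(4-oxopentyl)cycloheptane-1,3-dione
Product: 9 ketol, (1S,4S,5S)-4-acetyl-5-hydroxy-1-methylbicyclo[5.3.0]decan-10-one in route numbering (cis-fused; 1-CH3, 5-OH and 4-acetyl all β)
Conditions: 9-amino-9-deoxy-epi-quinidine or 9-amino-9-deoxy-epi-quinine (20 mol%, pseudo-enantiomer giving the (1S,4S,5S) ketol), AcOH (60 mol%), toluene, rt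
Reagents that add atoms: none
Why: The primary amine of the catalyst condenses with the side-chain methyl ketone, the derived enamine that is nucleophilic at C4 adds to one of the two enantiotopic ring carbonyls, which is activated by a hydrogen bond from the protonated quinuclidine, and hydrolysis of the iminium releases the ketol and the catalyst. The closest known reaction type is the amine-catalysed intramolecular aldol desymmetrisation of 2,2-disubstituted cyclic 1,3-diones (Hajos–Parrish–Eder–Sauer–Wiechert reaction), used here in the enolexo sense that 1,6-diketones normally follow. The five-membered ring C1–C2–C3–C4–C5 closes by a 5-(enolexo)-exo-trig attack that forms the C4–C5 bond. C1 and C5 are set together by the catalyst's choice of carbonyl, the three-atom tether from C1 allows only a cis ring fusion (C1–CH3 and C5–OH on one face), and C4 should place its acetyl cis to the new hydroxyl because the hydrogen-bonded, chair-like transition state holds the iminium carbon beside the developing alkoxide, an arrangement that is also expected to be the more stable one (acetyl anti to C6 and hydrogen-bonded to OH). The step needs enantiotopic-group selectivity, a single regiochemistry of enamine use and survival of the tertiary ketol; the substrate secures the second point because every other closure (methyl-side enamine or ring enamine) would have to form a seven-membered ring, the quaternary C1 rules out enolisation between the ring carbonyls, and the mild acid at room temperature should hold back dehydration.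

Step 6
Reactants: 9 ketol; 10 triethylsilyl trifluoromethanesulfonate
Product: 11 triethylsilyl ether of 9 (5β-OSiEt3, 4β-acetyl, C10 ketone)
Conditions: TESOTf (1.5 equiv), 2,6-lutidine (3 equiv), CH2Cl2, −78 → 0 °C
Reagents that add atoms: triethylsilyl trifluoromethanesulfonate (10), CC[Si](CC)(CC)OS(=O)(=O)C(F)(F)F
Why: A silyl triflate with a hindered pyridine base silylates even the congested tertiary C5–OH (silyl ether formation) faster than it enolises the ketones at low temperature, and the ether closes the retro-aldol channel before the basic steps that follow.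

Step 7
Reactants: 11 triethylsilyl ether of 9; 12 methyltriphenylphosphonium bromide
Product: 13 4β-isopropenyl-1β-methyl-5β-(triethylsilyloxy) C10 ketone
Conditions: Ph3PCH3Br (1.5 equiv), KOtBu (1.4 equiv), THF, 0 °C → rt
Reagents that add atoms: methyltriphenylphosphonium bromide (12), C[P+](c1ccccc1)(c1ccccc1)c1ccccc1.[Br-]
Why: Wittig methylenation should take the methyl ketone, which is far less hindered than the C10 carbonyl flanked by the quaternary C1, and the ylide at 0 °C should leave the C4 stereocentre untouched.

Step 8
Reactants: 13 4β-isopropenyl C10 ketone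
Product: 14 4β-isopropyl-1β-methyl-5β-(triethylsilyloxy) C10 ketone
Conditions: H2 (1 atm), 10% Pd/C, EtOAc, rt
Reagents that add atoms: none
Why: Catalytic hydrogenation of the 1,1-disubstituted alkene gives the isopropyl group without forming a stereocentre and without touching the hindered ketone or the silyl ether.

Step 9
Reactants: 14 4β-isopropyl C10 ketone; 15 N-phenylbis(trifluoromethanesulfonimide)
Product: 17 C10 enol triflate (C9=C10 with OTf on C10), via potassium C9=C10 enolate 16 (not isolated)
Conditions: KN(SiMe3)2 (1.2 equiv), THF, −78 °C; then PhNTf2 (1.3 equiv), −78 → 0 °C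
Reagents that add atoms: N-phenylbis(trifluoromethanesulfonimide) (15), FC(F)(F)S(=O)(=O)N(c1ccccc1)S(=O)(=O)C(F)(F)F
Why: Because C1 is quaternary the C10 ketone can enolise only towards C9, so deprotonation and O-sulfonylation with PhNTf2 (enol triflate formation) should give a single regioisomer.

Step 10
Reactants: 17 C10 enol triflate
Product: 18 C9=C10 alkene (4β-isopropyl, 1β-methyl, 5β-OSiEt3)
Conditions: Pd(OAc)2 (5 mol%), PPh3 (10 mol%), HCO2H (2 equiv), n-Bu3N (3 equiv), DMF, 60 °C
Reagents that add atoms: none
Why: Palladium-catalysed formate reduction of an enol triflate (oxidative addition, formate-to-hydride exchange with loss of CO2, reductive elimination) replaces OTf by H and leaves the double bond exactly at C9=C10.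

Step 11
Reactants: 18 C9=C10 alkene; 19 tert-butyl hydroperoxide
Product: 20 C8 enone (C8=O conjugated with C9=C10)
Conditions: Rh2(cap)4 (dirhodium tetracaprolactamate, 1 mol%), t-BuOOH (70% aq., 5 equiv), K2CO3 (0.5 equiv), CH2Cl2, rt
Reagents that add atoms: tert-butyl hydroperoxide (19), CC(C)(C)OO
Why: This dirhodium-catalysed allylic oxidation abstracts hydrogen from the only allylic C–H position, C8 (the other allylic atom, C1, is quaternary), and the allyl radical should be oxygenated at the unhindered C8 terminus and not at the neopentyl C10, giving the transposed enone.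

Step 12
Reactants: 20 C8 enone; 15 N-phenylbis(trifluoromethanesulfonimide)
Product: 22 C8 enol triflate (C8=C9 with OTf on C8), via lithium C8=C9 enolate 21 (not isolated)
Conditions: Li (2.1 equiv), t-BuOH (1.0 equiv), NH3(l)/THF, −78 °C; NH3 evaporated; then PhNTf2 (1.5 equiv), THF, 0 °C → rt
Reagents that add atoms: N-phenylbis(trifluoromethanesulfonimide) (15), FC(F)(F)S(=O)(=O)N(c1ccccc1)S(=O)(=O)C(F)(F)F
Why: Dissolving-metal conjugate reduction of the enone delivers the lithium enolate with its double bond fixed at C8=C9 (reductive enolate formation), and trapping on oxygen with PhNTf2 before any proton transfer should preserve that regiochemistry in the enol triflate.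

Step 13
Reactants: 22 C8 enol triflate; 23 methylmagnesium bromide
Product: 24 8-methyl C8=C9 alkene (5β-OSiEt3, 4β-isopropyl, 1β-methyl)
Conditions: MeMgBr (1.5 equiv), Fe(acac)3 (5 mol%), THF/NMP, −30 → 0 °C
Reagents that add atoms: methylmagnesium bromide (23), C[Mg]Br
Why: Iron-catalysed Kumada-type cross-coupling of alkenyl triflates with methylmagnesium bromide is fast at low temperature, keeps the double bond in place and tolerates the silyl ether, so it should give the C8-methyl trisubstituted alkene.

Step 14
Reactants: 24 8-methyl C8=C9 alkene silyl ether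
Product: 25 alkenol (8-methyl C8=C9 alkene with free 5β-OH, 4β-isopropyl, 1β-methyl)
Conditions: n-Bu4NF (3 equiv), THF, rt → 50 °C
Reagents that add atoms: none
Why: Fluoride-mediated desilylation, driven by the strong Si–F bond, should free the tertiary C5–OH under non-acidic conditions that cannot ionise the tertiary or allylic positions.

Step 15
Reactants: 25 alkenol; 19 tert-butyl hydroperoxide
Product: 26 8β,9β-epoxide (epoxide oxygen on the face of the 5β-OH; C8 methyl now α)
Conditions: VO(acac)2 (5 mol%), t-BuOOH (1.5 equiv, decane solution), CH2Cl2, 0 °C → rt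
Reagents that add atoms: tert-butyl hydroperoxide (19), CC(C)(C)OO
Why: In this hydroxyl-directed vanadium-catalysed epoxidation the C5 vanadate ester carries the bound alkyl peroxide across the seven-membered ring to the face of the bishomoallylic C8=C9 bond on which the C5 oxygen stands, so C8 and C9 should both receive oxygen on the β face while the undirected background reaction is slow.

Step 16
Reactants: 26 8β,9β-epoxide; 27 water
Product: 28 triol, (1R,4R,5S,8R,9R) in route numbering (5β-OH, 8α-OH with 8β-CH3, 9β-OH)
Conditions: HClO4 (cat.), THF/H2O, 0 °C → rt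
Reagents that add atoms: water (27), O
Why: Acid-catalysed epoxide hydrolysis opens the protonated oxirane at the tertiary carbon C8 with inversion (borderline SN2 attack of water from the α face), so C8 should end with α-OH and β-CH3 while C9 keeps its β-oxygen, which is the trans-diol of the target.

Step 17
Reactants: 28 triol; 29 4-methoxybenzoyl chloride
Product: 30 target, (1R,4R,5S,8R,9R)-5,8-dihydroxy-4-isopropyl-1,8-dimethylbicyclo[5.3.0]decan-9-yl 4-methoxybenzoate in route numbering
Conditions: 4-MeOC6H4COCl (1.3 equiv), pyridine (3 equiv), DMAP (0.1 equiv), CH2Cl2, 0 °C → rt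
Reagents that add atoms: 4-methoxybenzoyl chloride (29), COc1ccc(cc1)C(Cl)=O
Why: DMAP-catalysed acylation with the acid chloride (nucleophilic catalysis) should distinguish the single secondary hydroxyl at C9 from the two tertiary hydroxyls at C5 and C8 and touches no stereocentre.

**Compound list**

1 | cycloheptane-1,3-dione | O=C1CCCCC(=O)C1 | starting material
2 | iodomethane | CI | starting material
3 | 2-methylcycloheptane-1,3-dione | CC1C(=O)CCCCC1=O | intermediate
4 | allyl acetate | C=CCOC(C)=O | starting material
5 | 2-allyl-2-methylcycloheptane-1,3-dione | C=CCC1(C)C(=O)CCCCC1=O | intermediate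
6 | methyl vinyl ketone (but-3-en-2-one) | CC(=O)C=C | starting material
7 | (E)-2-methyl-2-(4-oxopent-2-en-1-yl)cycloheptane-1,3-dione | CC(=O)/C=C/CC1(C)C(=O)CCCCC1=O | intermediate
8 | 2-methyl-2-(4-oxopentyl)cycloheptane-1,3-dione | CC(=O)CCCC1(C)C(=O)CCCCC1=O | intermediate
9 | ketol, (1S,4S,5S)-4-acetyl-5-hydroxy-1-methylbicyclo[5.3.0]decan-10-one (route numbering, cis-fused) | O=C1[C@@]2(C)CC[C@H](C(C)=O)[C@@]2(O)CCCC1 | intermediate
10 | triethylsilyl trifluoromethanesulfonate | CC[Si](CC)(CC)OS(=O)(=O)C(F)(F)F | starting material
11 | triethylsilyl ether of 9 | O=C1[C@@]2(C)CC[C@H](C(C)=O)[C@@]2(O[Si](CC)(CC)CC)CCCC1 | intermediate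
12 | methyltriphenylphosphonium bromide | C[P+](c1ccccc1)(c1ccccc1)c1ccccc1.[Br-] | starting material
13 | 4β-isopropenyl-1β-methyl-5β-(triethylsilyloxy) C10 ketone | O=C1[C@@]2(C)CC[C@H](C(C)=C)[C@@]2(O[Si](CC)(CC)CC)CCCC1 | intermediate
14 | 4β-isopropyl-1β-methyl-5β-(triethylsilyloxy) C10 ketone | O=C1[C@@]2(C)CC[C@H](C(C)C)[C@@]2(O[Si](CC)(CC)CC)CCCC1 | intermediate
15 | N-phenylbis(trifluoromethanesulfonimide) | FC(F)(F)S(=O)(=O)N(c1ccccc1)S(=O)(=O)C(F)(F)F | starting material
16 | potassium C9=C10 enolate of 14 | C1=C([O-])[C@@]2(C)CC[C@H](C(C)C)[C@@]2(O[Si](CC)(CC)CC)CCC1.[K+] | intermediate (not isolated)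
17 | C10 enol triflate (C9=C10) | C1=C(OS(=O)(=O)C(F)(F)F)[C@@]2(C)CC[C@H](C(C)C)[C@@]2(O[Si](CC)(CC)CC)CCC1 | intermediate
18 | C9=C10 alkene | C1=C[C@@]2(C)CC[C@H](C(C)C)[C@@]2(O[Si](CC)(CC)CC)CCC1 | intermediate
19 | tert-butyl hydroperoxide | CC(C)(C)OO | starting material
20 | C8 enone (C8=O, C9=C10) | O=C1C=C[C@@]2(C)CC[C@H](C(C)C)[C@@]2(O[Si](CC)(CC)CC)CC1 | intermediate
21 | lithium C8=C9 enolate | [Li+].[O-]C1=CC[C@@]2(C)CC[C@H](C(C)C)[C@@]2(O[Si](CC)(CC)CC)CC1 | intermediate (not isolated)
22 | C8 enol triflate (C8=C9) | FC(F)(F)S(=O)(=O)OC1=CC[C@@]2(C)CC[C@H](C(C)C)[C@@]2(O[Si](CC)(CC)CC)CC1 | intermediate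
23 | methylmagnesium bromide | C[Mg]Br | starting material
24 | 8-methyl C8=C9 alkene, 5β-triethylsilyl ether | CC1=CC[C@@]2(C)CC[C@H](C(C)C)[C@@]2(O[Si](CC)(CC)CC)CC1 | intermediate
25 | alkenol (8-methyl C8=C9 alkene, free 5β-OH) | CC1=CC[C@@]2(C)CC[C@H](C(C)C)[C@@]2(O)CC1 | intermediate
26 | 8β,9β-epoxide of 25 | C[C@]12CC[C@]3(O)[C@@H](C(C)C)CC[C@]3(C)C[C@H]1O2 | intermediate
27 | water | O | starting material
28 | triol (5β-OH, 8α-OH, 9β-OH; 8β-CH3) | O[C@@H]1C[C@@]2(C)CC[C@H](C(C)C)[C@@]2(O)CC[C@@]1(C)O | intermediate
29 | 4-methoxybenzoyl chloride | COc1ccc(cc1)C(Cl)=O | starting material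
30 | target, 9β-(4-methoxybenzoyloxy)-5β,8α-diol | COc1ccc(C(=O)O[C@@H]2C[C@@]3(C)CC[C@H](C(C)C)[C@@]3(O)CC[C@@]2(C)O)cc1 | target

**Step count and risks**

Total step count: 17. Longest linear sequence: 17 steps (fully linear, from 1 to 30).

Steps most likely to fail:

1. Step 5. The hindered ring carbonyl may react so slowly that the ketol dehydrates to the C4=C5 enone before it accumulates, or the amine may discriminate the two enantiotopic carbonyls poorly. The fallback sets out from enone-dione 7 and uses a copper hydride reductive aldol cyclisation (Cu(OAc)2·H2O, a chiral bisphosphine such as DTBM-SEGPHOS of the appropriate hand, 1,1,3,3-tetramethyldisiloxane, toluene, fluoride work-up). Hydride adds 1,4 to the enone, the copper enolate is nucleophilic at C4 by construction and adds to a ring carbonyl through a chair Zimmerman–Traxler transition state, which should give the same cis-fused ketol with acetyl cis to hydroxyl. It comes back to the route at 9 and passes by 8; it makes no compound outside the list (F0).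

2. Step 15. Delivery of oxygen from the C5 hydroxyl across the ring may be geometrically poor, so that epoxidation is slow and unselective between the two faces, or the epoxy alcohol may be opened by the Lewis-acidic vanadium. The fallback replaces directed by steric control and switches the regiochemistry of opening. It sets out from silyl ether 24: m-CPBA with NaHCO3 in CH2Cl2 should attack the face away from the C5 silyloxy and C1 methyl groups and give the 8α,9α-epoxide silyl ether F1. Aqueous NaOH in DMSO at 90 °C should open it at the less substituted C9 with inversion to the silyl ether diol F2, which already has the 8α-OH/9β-OH array. n-Bu4NF then removes the silyl group and the route is rejoined at triol 28. Any β-epoxide formed alongside leads to the same diol under acid (attack at C8), so a mixture of faces is not lost.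

3. Step 11. The allyl radical may be oxygenated at C10 as well as at C8, the oxidation may stall, or the tertiary C–H of the isopropyl group may be attacked. The fallback is a Wharton carbonyl transposition without radical chemistry and sets out from ketone 14. IBX in DMSO/toluene at 70 °C dehydrogenates it to the C8=C9 enone F3, and H2O2/NaOH in MeOH gives the 8,9-epoxy ketone F4. Hydrazine hydrate with AcOH in MeOH forms the epoxy hydrazone F5 (not isolated), which loses nitrogen to give the C9=C10 allylic alcohol with OH at C8, F6. Dess–Martin oxidation of F6 returns to the route at enone 20; steps 9 and 10 are then not needed.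

**Further compounds**

F0 | step 5 | none | none
F1 | step 15 | 8α,9α-epoxide, 5β-triethylsilyl ether | C[C@@]12CC[C@]3(O[Si](CC)(CC)CC)[C@@H](C(C)C)CC[C@]3(C)C[C@@H]1O2
F2 | step 15 | 8α,9β-diol, 5β-triethylsilyl ether | O[C@@H]1C[C@@]2(C)CC[C@H](C(C)C)[C@@]2(O[Si](CC)(CC)CC)CC[C@@]1(C)O
F3 | step 11 | C8=C9 enone conjugated with the C10 ketone, 5β-triethylsilyl ether | O=C1[C@@]2(C)CC[C@H](C(C)C)[C@@]2(O[Si](CC)(CC)CC)CCC=C1
F4 | step 11 | 8,9-epoxy C10 ketone (either epoxide face) | O=C1[C@@]2(C)CC[C@H](C(C)C)[C@@]2(O[Si](CC)(CC)CC)CCC3OC13
F5 | step 11 | hydrazone of F4 (not isolated) | NN=C1[C@@]2(C)CC[C@H](C(C)C)[C@@]2(O[Si](CC)(CC)CC)CCC3OC13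
F6 | step 11 | C9=C10 allylic alcohol with OH at C8 (either C8 epimer) | OC1C=C[C@@]2(C)CC[C@H](C(C)C)[C@@]2(O[Si](CC)(CC)CC)CC1
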